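## Structural features

Compound 24 is a daucane-type hydroazulene in which cyclopentane ring A (C1–C5) is trans-fused along C1–C5 to cycloheptene ring B (C5, C6, C7, C8, C9, C10, C1), whose only alkene is C8=C9 with a methyl group on C8. Six stereocentres form two runs around the ring fusion, C10–C1–C2 and C4–C5–C6: C1 is quaternary (angular methyl), C4 is a tertiary carbinol bearing isopropyl, C2 is a free secondary carbinol, and C6 and C10 carry (Z)-2-methylbut-2-enoate (angelate) esters. Taking the face of the C5 hydrogen as β, the C1 methyl, the C2 oxygen and the C4 hydroxyl are α (isopropyl β) and the C6 and C10 oxygens are β, so the C10 oxygen is trans to the angular methyl and 1,3-anti to the C2 oxygen. The fragile groups are the angelates (isomerisation to tiglates under base, nucleophiles or heat; migration from O10 to a free O2), the allylic C10 ester and the tertiary C4 alcohol, and every intermediate with a C4 carbonyl also has leaving groups β to it at C6 and C2. The real difficulty lies in the quaternary C1 wedged between three oxygenated carbons, in placing the C10 oxygen on the face a hydride reagent would not choose, and in telling three secondary hydroxyls apart. Because the C6 and C10 esters are identical, only C2 has to be distinguished. The key step exploits the fact that C1 is at once the β-carbon of a C4 carbonyl (through C5) and the neighbour of oxygenated C10: an acyl radical at C10 can add to C1 of a C5=C1 enone in ring A, closing ring B and creating the quaternary centre.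

## Logic of the disconnections

24 back to 21 and two equivalents of 22 (through 23). The two acyl–oxygen bonds at O6 and O10 are cut together, and O2 is given a temporary p-nitrobenzoate. Both esters derive from the same acid, so one double esterification replaces two protect–acylate cycles. The forward steps require that O2 stays masked through a warm esterification and is then released without touching two angelates. 21 must offer only two acylable hydroxyls, which holds because the C4 hydroxyl is tertiary.

21 back to 19 (through 20). The C10–H bond and the O2–acyl bond are cut in one move, and the C6 silyl ether is restored. The C10 oxygen is trans to the angular methyl, so hydride must arrive from the methyl face, where the only handle is O2, β to the C10 carbonyl. A Tishchenko-type delivery from O2 sets C10 and leaves O2 acylated, which settles the C2/C10 differentiation that a plain directed reduction would leave open. The demand is a free O2 beside a protected O6, hence silyl groups of graded stability in 18.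

19 back to 17 (through 18). The C4–isopropyl bond is cut, returning C4 to the ketone that the ring closure needs. The nucleophile must choose C4 over C10, approach from the face of the C5 hydrogen, and not act as a base toward a ketone with two β-silyloxy groups.

17 back to 16. The C1–C10 bond and the C5–H bond are cut. Ring B opens to a chain on C5 of a flat cyclopentenone, and the quaternary centre, the seven-membered ring and the trans fusion disappear together. The forward step must attack the hindered β-carbon in the 7-endo mode on the face anti to the C2 silyloxy group, deliver hydrogen to C5 anti to the new methyl, and start from a Z chain.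

16 back to 10 and 15 (through 14 and 13). The C10–Se bond is cut to the acid, the C4 carbonyl retreats to a silylated carbinol, and the O6–C10 bond is re-formed to a lactone. The lactone guarantees the Z geometry and protects O6 without a protecting group. The masked C4 carbonyl keeps hydroxide away from a β-silyloxy enone, and selenium enters last so that no oxidation follows it. The seco acid must be silylated before it can relactonise, and the C4 silyl group must come off beside two others.

10 back to 8 (through 9). The C8=C9 bond (metathesis) and the O6–C10 acyl bond are cut; C9 and C10 then arrive as an acryloyl unit and the alkene geometry follows from the ring size. The metathesis must form a trisubstituted alkene and ignore the tetrasubstituted ring alkene.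

8 back to 7. The C6–C7 bond is cut, so the C6 stereocentre is set by a chiral methallylboron reagent on a simple aldehyde. Reagent control must outweigh the existing centres at C2 and C4.

7 back to 3 (through 6, 5 and 4). The C5–C6 bond (formyl carbon) is cut to an alkenyl iodide, C4 returns to the ketone, and the C5–I bond is cut. This requires α-iodination of a β-methyl enone and halogen–lithium exchange without silyl migration.

3 back to 1 (through 2). The C1–CH3 bond is cut, leaving 1, a commercial enantiopure enone whose stereocentre becomes C2 and controls all the others. Conjugate addition and re-oxidation must not eliminate the β-silyloxy group.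

## Other disconnections considered

Alternative 1: The cut is C7–C8, made in ring-contracted form. Ring B is traced back to a six-membered ring (C1, C5, C6, C8, C9, C10) in the β-hydroxy acid A2, whose C6 carries a hydroxyl and the C7 acetic acid arm. In the forward step, anodic oxidation at graphite expels CO2. The C7 radical closes on the C8=C9 alkene and reopens with C8 bonded to C7 (a 1,2-alkenyl shift), and the C6 hydroxyalkyl radical is oxidised to the ketone of hydroazulenone A1.
- In favour: the quaternary C1, the trans fusion, the C4 carbinol and the C10 oxygen would all be set in hydrindane chemistry, which is better charted than hydroazulene chemistry. No selenium, silane or high dilution is needed.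
- Against: A1 is a β,γ-unsaturated ketone with acidic C7 hydrogens, so migration of the alkene into conjugation threatens the one alkene position that must be kept. The trisubstituted alkene and the free tertiary alcohol are oxidisable at the anode. Over-oxidation of the C7 radical to a cation would open a competing shift of C5. C6 would still need a β-selective reduction.
- Comparison: on structure, the chosen plan stakes ring B on one radical addition to a crowded carbon, this plan on the survival of a deconjugated enone. On mechanism the alternative is the better in one respect: C10 would be a protected carbinol of the right configuration before ring B exists, so the directed reduction and temporary C2 ester (steps 15 to 19) would be unnecessary. On step economy it is the weaker, since A2 needs five stereocentres and a two-carbon homologation before the key step, which is expected to cost more than the thirteen steps to 17.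

Alternative 2: Two bonds are cut, C7–C8 and C1–C10, dividing ring B into the cyclopentenyl diene A4 (C1=C5–C6(OEt)=C7) and the siloxyvinyl diazo ester A5 (C8, C9, C10). In the forward step Rh2(DOSP)4 decomposes A5 and the ethoxyvinyl group of A4 is cyclopropanated (C7–C8 and a transient C6–C8 bond). A divinylcyclopropane (Cope) rearrangement through a boat transition state then forms C1–C10 and gives the cycloheptadiene A3.
- In favour: the route is convergent and makes two ring bonds in one operation. The concerted rearrangement relays the alkene geometry of A5 to C10 relative to C1, which is better than the chosen plan, where C10 needs a separate directed reduction.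
- Against: the rearrangement must bond C10 to the fully substituted C1 of a tetrasubstituted ring alkene, so the sequence may stall after the cyclopropanation. A3 carries an ester at C8 where a methyl is needed and an enol ether at C6, so an ester-to-methyl reduction, a C6 reduction and a C5 protonation that must give the trans fusion follow. C4 arrives as a secondary silyl ether to be oxidised and isopropylated late, next to a base-sensitive C6 oxygen.
- Comparison: on structure the plans are equal in that both create the quaternary C1 in the ring-forming event. On mechanism a pericyclic step is more predictable than a radical chain, a point for the alternative. On step economy the short assembly of A3 is offset by corrections at C8, C6, C5 and C4, estimated to exceed the six steps from 17 to 24.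

Alternative 3: The cut is C9–C10. The precursor A7 is a cyclopentane whose quaternary C1 bears the C10 aldehyde and whose C5 bears the C6–C9 chain ending in a (Z)-alkenyl iodide. CrCl2 with catalytic NiCl2 activates the carbon–iodine bond of A7, and the resulting carbon–chromium bond adds to the aldehyde and closes ring B as the allylic alcohol A6.
- In favour: the reaction is chemoselective, tolerates silyl ethers, keeps the alkene geometry and is dependable for medium rings. C10 arrives as the only free hydroxyl and could be esterified at once, which is better than the C2/C10 handling of the chosen plan.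
- Against: the configuration at C10 (hydroxyl trans to the methyl, on a neopentyl aldehyde) is not secured, and correcting it by oxidation and directed reduction brings back the chosen plan's problem. The whole difficulty moves into A7, a cyclopentane with four contiguous stereocentres, including the quaternary C1 carrying an aldehyde, built without the help of a ring closure. Chromium salts are needed in large excess.
- Comparison: on structure the chosen plan creates C1 and ring B together from a flat cyclopentenone, whereas this plan needs C1 beforehand. On mechanism a polar addition to an aldehyde is safer than a radical addition to a tetrasubstituted alkene, a point for the alternative. On step economy the route to A7 is expected to be longer. The two are equal in needing high dilution for the ring closure.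

Key step: step 13

Remarks on the chemistry:
- The methallylborane made from (+)-α-pinene is taken to add to the si face of aldehyde 7, as it does with benzaldehyde; if the stereocentres of 7 oppose it, the fallback for step 7 applies.
- The C4 carbinol centre of 5 to 13 is drawn as the cis isomer expected from hydride attack anti to the silyloxy group; its configuration is immaterial because step 11 returns it to a carbonyl.
- The silyl groups of 16 and 17 are TBS on O2 and TBDPS on O6, so that O2 can be freed before O6.
- Step 18 consumes two molecules of 22 per molecule of 21, one for each of the two secondary hydroxyls.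

Step 1
Reactants: 1 (R)-4-(tert-butyldimethylsilyloxy)cyclopent-2-en-1-one
Product: 2 trimethyl{[(3R,4R)-4-(tert-butyldimethylsilyloxy)-3-methylcyclopent-1-en-1-yl]oxy}silane (methyl trans to the silyloxy group)
Conditions: MeMgBr, CuBr·SMe2 (10 mol%), TMSCl, THF, −78 °C
Reagents that add atoms: methylmagnesium bromide C[Mg]Br; chlorotrimethylsilane C[Si](C)(C)Cl
Why: Copper-catalysed conjugate addition anti to the silyloxy group; trapping the enolate as its silyl enol ether at −78 °C prevents enolate equilibration and E1cB loss of the silyloxy group and fixes the enol position for step 2; the methyl-bearing centre is transient.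

Step 2
Reactants: 2 trimethyl{[(3R,4R)-4-(tert-butyldimethylsilyloxy)-3-methylcyclopent-1-en-1-yl]oxy}silane
Product: 3 (R)-4-(tert-butyldimethylsilyloxy)-3-methylcyclopent-2-en-1-one
Conditions: Pd(OAc)2 (10 mol%), O2 (1 atm), DMSO, rt
Reagents that add atoms: none
Why: Saegusa–Ito oxidation; the palladium enolate has a single β-hydrogen, on the methyl-bearing carbon, so the enone returns regiospecifically and the silyloxy stereocentre (later C2) is untouched.

Step 3
Reactants: 3 (R)-4-(tert-butyldimethylsilyloxy)-3-methylcyclopent-2-en-1-one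
Product: 4 (R)-4-(tert-butyldimethylsilyloxy)-2-iodo-3-methylcyclopent-2-en-1-one
Conditions: I2, pyridine/CH2Cl2 (1:1), DMAP (cat.), rt
Reagents that add atoms: iodine II
Why: α-Iodination of an enone by addition–elimination (pyridine adds to the β-carbon, the enolate is iodinated, pyridine leaves); known for 3-methylcycloalkenones though slower than for unsubstituted enones, and it places the handle on the future C5.

Step 4
Reactants: 4 (R)-4-(tert-butyldimethylsilyloxy)-2-iodo-3-methylcyclopent-2-en-1-one
Product: 5 (1S,4R)-4-(tert-butyldimethylsilyloxy)-2-iodo-3-methylcyclopent-2-en-1-ol (cis)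
Conditions: NaBH4, CeCl3·7H2O, MeOH, −78 to −20 °C
Reagents that add atoms: none
Why: Luche 1,2-reduction; hydride enters anti to the silyloxy group to give mainly the cis alcohol, which only serves to mask the C4 carbonyl until step 11.

Step 5
Reactants: 5 (1S,4R)-4-(tert-butyldimethylsilyloxy)-2-iodo-3-methylcyclopent-2-en-1-ol
Product: 6 tert-butyl{[(1R,4S)-3-iodo-2-methyl-4-(triethylsilyloxy)cyclopent-2-en-1-yl]oxy}dimethylsilane (cis)
Conditions: TESCl, imidazole, DMF, 0 °C to rt
Reagents that add atoms: chlorotriethylsilane CC[Si](Cl)(CC)CC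
Why: Silylation of the secondary alcohol; the triethylsilyl ether is the most labile of the three silyl groups used and can later be removed beside TBS and TBDPS ethers.

Step 6
Reactants: 6 tert-butyl{[(1R,4S)-3-iodo-2-methyl-4-(triethylsilyloxy)cyclopent-2-en-1-yl]oxy}dimethylsilane
Product: 7 (3R,5S)-3-(tert-butyldimethylsilyloxy)-2-methyl-5-(triethylsilyloxy)cyclopent-1-ene-1-carbaldehyde
Conditions: t-BuLi (2.1 equiv), Et2O, −78 °C; DMF; H2O
Reagents that add atoms: N,N-dimethylformamide CN(C)C=O
Why: Iodine–lithium exchange and formylation of the alkenyllithium; ether at −78 °C disfavours O-to-C silyl migration, and a ring-bound alkenyllithium has no β-elimination pathway.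

Step 7
Reactants: 7 (3R,5S)-3-(tert-butyldimethylsilyloxy)-2-methyl-5-(triethylsilyloxy)cyclopent-1-ene-1-carbaldehyde
Product: 8 (1S)-1-[(3R,5S)-3-(tert-butyldimethylsilyloxy)-2-methyl-5-(triethylsilyloxy)cyclopent-1-en-1-yl]-3-methylbut-3-en-1-ol
Conditions: (−)-Ipc2BOMe, methallylMgCl, Et2O, −78 °C; then 7, −78 °C; NaOH, H2O2
Reagents that add atoms: B-methallyldiisopinocampheylborane from (−)-Ipc2BOMe (formed in the flask) C=C(C)CB([C@@H]1C[C@@H]2C[C@H]([C@H]1C)C2(C)C)[C@@H]1C[C@@H]2C[C@H]([C@H]1C)C2(C)C
Why: Brown methallylboration through a chair six-membered transition state; the borane derived from (+)-α-pinene adds to the si face of the aldehyde and sets C6 as S by reagent control, and conjugated aldehydes react cleanly in the 1,2 sense.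

Step 8
Reactants: 8 (1S)-1-[(3R,5S)-3-(tert-butyldimethylsilyloxy)-2-methyl-5-(triethylsilyloxy)cyclopent-1-en-1-yl]-3-methylbut-3-en-1-ol
Product: 9 (1S)-1-[(3R,5S)-3-(tert-butyldimethylsilyloxy)-2-methyl-5-(triethylsilyloxy)cyclopent-1-en-1-yl]-3-methylbut-3-en-1-yl prop-2-enoate
Conditions: acryloyl chloride, iPr2NEt, CH2Cl2, −20 to 0 °C
Reagents that add atoms: acryloyl chloride C=CC(Cl)=O
Why: O-Acylation of the secondary allylic alcohol; the acrylate supplies C9 and C10 and tethers them to O6 for the ring closure.

Step 9
Reactants: 9 (1S)-1-[(3R,5S)-3-(tert-butyldimethylsilyloxy)-2-methyl-5-(triethylsilyloxy)cyclopent-1-en-1-yl]-3-methylbut-3-en-1-yl prop-2-enoate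
Product: 10 (6S)-6-[(3R,5S)-3-(tert-butyldimethylsilyloxy)-2-methyl-5-(triethylsilyloxy)cyclopent-1-en-1-yl]-4-methyl-5,6-dihydro-2H-pyran-2-one
Conditions: second-generation Grubbs catalyst (5 mol%), CH2Cl2, 40 °C
Reagents that add atoms: none
Why: Ring-closing metathesis of an acrylate with a 1,1-disubstituted alkene, a standard entry to 4-methyl dihydropyranones; the six-membered ring enforces the Z geometry of C8=C9, and the tetrasubstituted ring alkene is inert.

Step 10
Reactants: 10 (6S)-6-[(3R,5S)-3-(tert-butyldimethylsilyloxy)-2-methyl-5-(triethylsilyloxy)cyclopent-1-en-1-yl]-4-methyl-5,6-dihydro-2H-pyran-2-one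
Product: 13 (2Z,5S)-5-(tert-butyldiphenylsilyloxy)-5-[(3R,5S)-3-(tert-butyldimethylsilyloxy)-5-hydroxy-2-methylcyclopent-1-en-1-yl]-3-methylpent-2-enoic acid, via lithium hydroxy carboxylate 11 (not isolated), via bis-silylated seco acid 12 (not isolated)
Conditions: LiOH, THF/H2O, rt; evaporate; TBDPSCl (2.5 equiv), imidazole, DMF, 45 °C; then PPTS, MeOH, rt
Reagents that add atoms: lithium hydroxide [Li+].[OH-]; tert-butyl(chloro)diphenylsilane CC(C)(C)[Si](Cl)(c1ccccc1)c1ccccc1
Why: Saponification opens the lactone to the Z hydroxy carboxylate, which as a salt cannot relactonise; both oxygens are silylated, and mild acid methanolysis then cleaves the silyl ester and the allylic triethylsilyl ether while the TBS and TBDPS ethers persist.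

Step 11
Reactants: 13 (2Z,5S)-5-(tert-butyldiphenylsilyloxy)-5-[(3R,5S)-3-(tert-butyldimethylsilyloxy)-5-hydroxy-2-methylcyclopent-1-en-1-yl]-3-methylpent-2-enoic acid
Product: 14 (2Z,5S)-5-(tert-butyldiphenylsilyloxy)-5-[(3R)-3-(tert-butyldimethylsilyloxy)-2-methyl-5-oxocyclopent-1-en-1-yl]-3-methylpent-2-enoic acid
Conditions: Dess–Martin periodinane, CH2Cl2, 0 °C to rt
Reagents that add atoms: none
Why: Dess–Martin oxidation of the allylic alcohol restores the cyclopentenone under neutral conditions that spare the acid, the silyl ethers and the Z enoate; it is placed before selenium enters the molecule.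

Step 12
Reactants: 14 (2Z,5S)-5-(tert-butyldiphenylsilyloxy)-5-[(3R)-3-(tert-butyldimethylsilyloxy)-2-methyl-5-oxocyclopent-1-en-1-yl]-3-methylpent-2-enoic acid; 15 diphenyl diselenide
Product: 16 Se-phenyl (2Z,5S)-5-(tert-butyldiphenylsilyloxy)-5-[(3R)-3-(tert-butyldimethylsilyloxy)-2-methyl-5-oxocyclopent-1-en-1-yl]-3-methylpent-2-eneselenoate
Conditions: PBu3, CH2Cl2, rt
Reagents that add atoms: none
Why: Phosphine-mediated selenoesterification (an acyloxyphosphonium ion is attacked by phenylselenolate); neutral and mild, and the fully substituted β-carbon of the enone resists conjugate addition of phosphine or selenolate.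

Step 13
Reactants: 16 Se-phenyl (2Z,5S)-5-(tert-butyldiphenylsilyloxy)-5-[(3R)-3-(tert-butyldimethylsilyloxy)-2-methyl-5-oxocyclopent-1-en-1-yl]-3-methylpent-2-eneselenoate
Product: 17 trans-fused 2α-(tert-butyldimethylsilyloxy)-6β-(tert-butyldiphenylsilyloxy)-1α,8-dimethyl-5β-H-hydroazul-8-ene-4,10-dione (locants C1–C10 and faces as defined under Structural features)
Conditions: (Me3Si)3SiH (1.5 equiv), AIBN (0.3 equiv), benzene, 80 °C, 5 mM, syringe pump over 8 h
Reagents that add atoms: none
Why: The silyl radical abstracts the phenylselanyl group from 16 to give the α,β-unsaturated C10 acyl radical, which adds to C1, the β-carbon of the cyclopentenone, and the resulting C5 radical, stabilised by the C4 carbonyl, takes hydrogen from the silane and carries the chain. The closest known reaction type is the 7-endo cyclisation of acyl radicals from selenoesters onto acrylates and enones; forming a quaternary centre at a fully substituted β-carbon lies at the edge of that precedent. Ring B closes in the 7-endo-trig mode: the nucleophilic acyl radical is polarity-matched with the electron-poor C1, whereas 6-exo attack at C5 would be mismatched and would give an unstabilised tertiary radical. C1 is set by the C2 silyloxy group, which shields the α face so that C10 bonds on the β face and the methyl ends up cis to O2; the (6S) silyloxy group can lie pseudo-equatorial in this folded transition state. C5 is set by hydrogen transfer from the bulky silane anti to the new angular methyl, giving the trans fusion, and being α to the C4 carbonyl it remains adjustable by mild base. The Z alkene inherited from lactone 10 keeps C10 within reach of C1, and an acyl radical that isomerises through its ketenyl form can return to the reactive geometry. Cyclisation must outrun reduction of the acyl radical to the aldehyde, which slow silane addition at high dilution secures; decarbonylation is not a concern for an alkenoyl radical.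

Step 14
Reactants: 17 trans-fused 2α-(tert-butyldimethylsilyloxy)-6β-(tert-butyldiphenylsilyloxy)-1α,8-dimethyl-5β-H-hydroazul-8-ene-4,10-dione
Product: 18 2α-(tert-butyldimethylsilyloxy)-6β-(tert-butyldiphenylsilyloxy)-4α-hydroxy-4β-isopropyl-1α,8-dimethyl-5β-H-hydroazul-8-en-10-one
Conditions: iPrMgCl, CeCl3, THF, −78 °C
Reagents that add atoms: isopropylmagnesium chloride CC(C)[Mg]Cl
Why: Organocerium 1,2-addition, whose low basicity suppresses enolisation, E1cB loss of the β-silyloxy groups and hydride transfer; the cyclopentanone C4 is more electrophilic and far less hindered than the conjugated, neopentyl C10 carbonyl, and attack on the face of the C5 hydrogen (anti to the C5–C6 bond, the C2 silyloxy group and the C1 methyl) gives the 4α-hydroxyl.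

Step 15
Reactants: 18 2α-(tert-butyldimethylsilyloxy)-6β-(tert-butyldiphenylsilyloxy)-4α-hydroxy-4β-isopropyl-1α,8-dimethyl-5β-H-hydroazul-8-en-10-one
Product: 19 6β-(tert-butyldiphenylsilyloxy)-2α,4α-dihydroxy-4β-isopropyl-1α,8-dimethyl-5β-H-hydroazul-8-en-10-one
Conditions: CSA, MeOH/CH2Cl2, rt
Reagents that add atoms: none
Why: Acid-catalysed methanolysis removes a TBS ether much faster than a TBDPS ether, so O2 is freed while O6 stays protected; C1 has no hydrogen, so the new β-hydroxy ketone cannot dehydrate.

Step 16
Reactants: 19 6β-(tert-butyldiphenylsilyloxy)-2α,4α-dihydroxy-4β-isopropyl-1α,8-dimethyl-5β-H-hydroazul-8-en-10-one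
Product: 20 6β-(tert-butyldiphenylsilyloxy)-4α,10β-dihydroxy-4β-isopropyl-1α,8-dimethyl-2α-(4-nitrobenzoyloxy)-5β-H-hydroazul-8-ene
Conditions: SmI2 (30 mol%), 4-O2NC6H4CHO (5 equiv), THF, −10 °C
Reagents that add atoms: 4-nitrobenzaldehyde O=Cc1ccc(cc1)[N+](=O)[O-]
Why: Evans–Tishchenko reduction; the samarium-bound hemiacetal formed at O2 transfers its hydride through a chair six-membered transition state to the α face of C10, so the 1,3-anti product with the 10β-hydroxyl forms and O2 leaves the step as its p-nitrobenzoate, which differentiates C2 from C10 without a separate protection.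

Step 17
Reactants: 20 6β-(tert-butyldiphenylsilyloxy)-4α,10β-dihydroxy-4β-isopropyl-1α,8-dimethyl-2α-(4-nitrobenzoyloxy)-5β-H-hydroazul-8-ene
Product: 21 4α,6β,10β-trihydroxy-4β-isopropyl-1α,8-dimethyl-2α-(4-nitrobenzoyloxy)-5β-H-hydroazul-8-ene
Conditions: TBAF, AcOH (1:1), THF, rt
Reagents that add atoms: none
Why: Fluoride desilylation of the TBDPS ether; buffering with acetic acid keeps the medium near neutral so that the aryl ester does not migrate from O2 to O10.

Step 18
Reactants: 21 4α,6β,10β-trihydroxy-4β-isopropyl-1α,8-dimethyl-2α-(4-nitrobenzoyloxy)-5β-H-hydroazul-8-ene; 22 angelic acid, (Z)-2-methylbut-2-enoic acid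
Product: 23 6β,10β-bis[(Z)-2-methylbut-2-enoyloxy]-4α-hydroxy-4β-isopropyl-1α,8-dimethyl-2α-(4-nitrobenzoyloxy)-5β-H-hydroazul-8-ene
Conditions: 22 (3 equiv), 2,4,6-trichlorobenzoyl chloride (3 equiv), Et3N, toluene, rt; then 21, 80 °C
Reagents that add atoms: angelic acid (second equivalent of 22) C/C=C(/C)C(=O)O
Why: Yamaguchi-type esterification through the mixed anhydride, run without DMAP because nucleophilic catalysts isomerise angelates to tiglates; each of the two secondary hydroxyls takes up one angeloyl group, so two molecules of 22 are consumed per molecule of 21, and the tertiary C4 hydroxyl is inert.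

Step 19
Reactants: 23 6β,10β-bis[(Z)-2-methylbut-2-enoyloxy]-4α-hydroxy-4β-isopropyl-1α,8-dimethyl-2α-(4-nitrobenzoyloxy)-5β-H-hydroazul-8-ene
Product: 24 (1R,2R,4R,5S,6S,10R)-2,4-dihydroxy-4-isopropyl-1,8-dimethyl-5-H-hydroazul-8-ene-6,10-diyl bis[(Z)-2-methylbut-2-enoate]
Conditions: K2CO3 (0.3 equiv), MeOH, 0 °C
Reagents that add atoms: none
Why: Base-catalysed transesterification; the electron-poor aryl ester is methanolysed much faster than the hindered, conjugated, α-branched angelates, releasing the C2 hydroxyl last.

## Compound list

1 | (R)-4-(tert-butyldimethylsilyloxy)cyclopent-2-en-1-one | O=C1C=C[C@H](O[Si](C)(C)C(C)(C)C)C1 | starting material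
2 | trimethyl{[(3R,4R)-4-(tert-butyldimethylsilyloxy)-3-methylcyclopent-1-en-1-yl]oxy}silane | C[C@@H]1C=C(O[Si](C)(C)C)C[C@H]1O[Si](C)(C)C(C)(C)C | intermediate
3 | (R)-4-(tert-butyldimethylsilyloxy)-3-methylcyclopent-2-en-1-one | O=C1C=C(C)[C@H](O[Si](C)(C)C(C)(C)C)C1 | intermediate
4 | (R)-4-(tert-butyldimethylsilyloxy)-2-iodo-3-methylcyclopent-2-en-1-one | O=C1C(I)=C(C)[C@H](O[Si](C)(C)C(C)(C)C)C1 | intermediate
5 | (1S,4R)-4-(tert-butyldimethylsilyloxy)-2-iodo-3-methylcyclopent-2-en-1-ol | O[C@H]1C[C@@H](O[Si](C)(C)C(C)(C)C)C(C)=C1I | intermediate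
6 | tert-butyl{[(1R,4S)-3-iodo-2-methyl-4-(triethylsilyloxy)cyclopent-2-en-1-yl]oxy}dimethylsilane | CC[Si](CC)(CC)O[C@H]1C[C@@H](O[Si](C)(C)C(C)(C)C)C(C)=C1I | intermediate
7 | (3R,5S)-3-(tert-butyldimethylsilyloxy)-2-methyl-5-(triethylsilyloxy)cyclopent-1-ene-1-carbaldehyde | CC[Si](CC)(CC)O[C@H]1C[C@@H](O[Si](C)(C)C(C)(C)C)C(C)=C1C=O | intermediate
8 | (1S)-1-[(3R,5S)-3-(tert-butyldimethylsilyloxy)-2-methyl-5-(triethylsilyloxy)cyclopent-1-en-1-yl]-3-methylbut-3-en-1-ol | C=C(C)C[C@H](O)C1=C(C)[C@H](O[Si](C)(C)C(C)(C)C)C[C@@H]1O[Si](CC)(CC)CC | intermediate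
9 | (1S)-1-[(3R,5S)-3-(tert-butyldimethylsilyloxy)-2-methyl-5-(triethylsilyloxy)cyclopent-1-en-1-yl]-3-methylbut-3-en-1-yl prop-2-enoate | C=CC(=O)O[C@@H](CC(C)=C)C1=C(C)[C@H](O[Si](C)(C)C(C)(C)C)C[C@@H]1O[Si](CC)(CC)CC | intermediate
10 | (6S)-6-[(3R,5S)-3-(tert-butyldimethylsilyloxy)-2-methyl-5-(triethylsilyloxy)cyclopent-1-en-1-yl]-4-methyl-5,6-dihydro-2H-pyran-2-one | O=C1C=C(C)C[C@H](O1)C2=C(C)[C@H](O[Si](C)(C)C(C)(C)C)C[C@@H]2O[Si](CC)(CC)CC | intermediate
11 | lithium (2Z,5S)-5-hydroxy-3-methyl-5-[(3R,5S)-3-(tert-butyldimethylsilyloxy)-2-methyl-5-(triethylsilyloxy)cyclopent-1-en-1-yl]pent-2-enoate | [Li+].[O-]C(=O)/C=C(/C)C[C@H](O)C1=C(C)[C@H](O[Si](C)(C)C(C)(C)C)C[C@@H]1O[Si](CC)(CC)CC | intermediate (not isolated)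
12 | tert-butyldiphenylsilyl (2Z,5S)-5-(tert-butyldiphenylsilyloxy)-3-methyl-5-[(3R,5S)-3-(tert-butyldimethylsilyloxy)-2-methyl-5-(triethylsilyloxy)cyclopent-1-en-1-yl]pent-2-enoate | O=C(/C=C(/C)C[C@H](O[Si](c1ccccc1)(c1ccccc1)C(C)(C)C)C1=C(C)[C@H](O[Si](C)(C)C(C)(C)C)C[C@@H]1O[Si](CC)(CC)CC)O[Si](c1ccccc1)(c1ccccc1)C(C)(C)C | intermediate (not isolated)
13 | (2Z,5S)-5-(tert-butyldiphenylsilyloxy)-5-[(3R,5S)-3-(tert-butyldimethylsilyloxy)-5-hydroxy-2-methylcyclopent-1-en-1-yl]-3-methylpent-2-enoic acid | OC(=O)/C=C(/C)C[C@H](O[Si](c1ccccc1)(c1ccccc1)C(C)(C)C)C1=C(C)[C@H](O[Si](C)(C)C(C)(C)C)C[C@@H]1O | intermediate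
14 | (2Z,5S)-5-(tert-butyldiphenylsilyloxy)-5-[(3R)-3-(tert-butyldimethylsilyloxy)-2-methyl-5-oxocyclopent-1-en-1-yl]-3-methylpent-2-enoic acid | OC(=O)/C=C(/C)C[C@H](O[Si](c1ccccc1)(c1ccccc1)C(C)(C)C)C1=C(C)[C@H](O[Si](C)(C)C(C)(C)C)CC1=O | intermediate
15 | diphenyl diselenide | c1ccc(cc1)[Se][Se]c1ccccc1 | starting material
16 | Se-phenyl (2Z,5S)-5-(tert-butyldiphenylsilyloxy)-5-[(3R)-3-(tert-butyldimethylsilyloxy)-2-methyl-5-oxocyclopent-1-en-1-yl]-3-methylpent-2-eneselenoate | O=C(/C=C(/C)C[C@H](O[Si](c1ccccc1)(c1ccccc1)C(C)(C)C)C1=C(C)[C@H](O[Si](C)(C)C(C)(C)C)CC1=O)[Se]c1ccccc1 | intermediate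
17 | trans-fused 2α-(tert-butyldimethylsilyloxy)-6β-(tert-butyldiphenylsilyloxy)-1α,8-dimethyl-5β-H-hydroazul-8-ene-4,10-dione | CC(C)(C)[Si](c1ccccc1)(c1ccccc1)O[C@H]1CC(C)=CC(=O)[C@@]2(C)[C@H](O[Si](C)(C)C(C)(C)C)CC(=O)[C@H]12 | intermediate
18 | 2α-(tert-butyldimethylsilyloxy)-6β-(tert-butyldiphenylsilyloxy)-4α-hydroxy-4β-isopropyl-1α,8-dimethyl-5β-H-hydroazul-8-en-10-one | CC(C)(C)[Si](c1ccccc1)(c1ccccc1)O[C@H]1CC(C)=CC(=O)[C@@]2(C)[C@H](O[Si](C)(C)C(C)(C)C)C[C@@](O)(C(C)C)[C@H]12 | intermediate
19 | 6β-(tert-butyldiphenylsilyloxy)-2α,4α-dihydroxy-4β-isopropyl-1α,8-dimethyl-5β-H-hydroazul-8-en-10-one | CC(C)(C)[Si](c1ccccc1)(c1ccccc1)O[C@H]1CC(C)=CC(=O)[C@@]2(C)[C@H](O)C[C@@](O)(C(C)C)[C@H]12 | intermediate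
20 | 6β-(tert-butyldiphenylsilyloxy)-4α,10β-dihydroxy-4β-isopropyl-1α,8-dimethyl-2α-(4-nitrobenzoyloxy)-5β-H-hydroazul-8-ene | CC(C)(C)[Si](c1ccccc1)(c1ccccc1)O[C@H]1CC(C)=C[C@@H](O)[C@@]2(C)[C@H](OC(=O)c3ccc(cc3)[N+](=O)[O-])C[C@@](O)(C(C)C)[C@H]12 | intermediate
21 | 4α,6β,10β-trihydroxy-4β-isopropyl-1α,8-dimethyl-2α-(4-nitrobenzoyloxy)-5β-H-hydroazul-8-ene | O[C@H]1CC(C)=C[C@@H](O)[C@@]2(C)[C@H](OC(=O)c3ccc(cc3)[N+](=O)[O-])C[C@@](O)(C(C)C)[C@H]12 | intermediate
22 | angelic acid, (Z)-2-methylbut-2-enoic acid | C/C=C(/C)C(=O)O | starting material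
23 | 6β,10β-bis[(Z)-2-methylbut-2-enoyloxy]-4α-hydroxy-4β-isopropyl-1α,8-dimethyl-2α-(4-nitrobenzoyloxy)-5β-H-hydroazul-8-ene | C/C=C(/C)C(=O)O[C@H]1CC(C)=C[C@@H](OC(=O)/C(C)=C\C)[C@@]2(C)[C@H](OC(=O)c3ccc(cc3)[N+](=O)[O-])C[C@@](O)(C(C)C)[C@H]12 | intermediate
24 | (1R,2R,4R,5S,6S,10R)-2,4-dihydroxy-4-isopropyl-1,8-dimethyl-5-H-hydroazul-8-ene-6,10-diyl bis[(Z)-2-methylbut-2-enoate] (CNP0249167.2; locants as defined under Structural features) | C/C=C(/C)C(=O)O[C@H]1CC(C)=C[C@@H](OC(=O)/C(C)=C\C)[C@@]2(C)[C@H](O)C[C@@](O)(C(C)C)[C@H]12 | target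

## Step count and least certain steps

Total: 19 steps. Longest linear sequence: 19 steps, from 1 to 24 (15 and 22 are purchased).

Step 13 (key step). The most likely failure is hydrogen transfer from the silane to the acyl radical before it has added to the crowded, fully substituted C1 (reduction in place of cyclisation). A second risk is hydrogen delivery to C5 on the wrong face. The fallback runs from 16 back to 17. Reduction of the selenoester with Bu3SnH and catalytic Pd(PPh3)4 (benzene, rt) gives the (Z)-enal F1. F1 is cyclised in a radical chain without stoichiometric hydride (catalytic methyl thioglycolate, di-tert-butyl hyponitrite, benzene, 60 °C). The thiyl radical abstracts the formyl hydrogen, the same acyl radical adds to C1, and the C5 radical is quenched by the thiol or by the aldehyde. Hydrogen return to the acyl radical merely regenerates F1, so the failure mode is removed and not just slowed. Should hydrogen arrive on the wrong face of C5, the ring fusion would be equilibrated with a trace of DBU at low temperature, with care because of the two β-silyloxy groups.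

Step 16. Hydride transfer may fail at the conjugated, neopentyl C10 carbonyl, the samarium alkoxide may trigger retro-aldol cleavage of C1–C2, or the nitro group may consume the SmI2 before the trivalent samarium catalyst forms. The fallback runs from 19 to 20. Me4NBH(OAc)3 in MeCN/AcOH at −20 °C (Evans–Saksena reduction, the same chair delivery from O2) gives the anti-diol F2. p-Nitrobenzoyl chloride in pyridine at −20 °C should then acylate the more accessible cyclopentanol O2 in preference to the axial, neopentyl allylic O10. Site selectivity then rests on sterics and no longer on the mechanism.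

Step 14. The risks are enolisation of the C4 ketone followed by E1cB loss of a silyloxy group, hydride transfer from the secondary Grignard reagent, and addition to C10. The fallback runs from 17 to 18. Isopropenylmagnesium bromide with CeCl3 (no β-hydrogen, less basic) gives the isopropenyl carbinol F3. Hydrogenation with RhCl(PPh3)3 then reduces the 1,1-disubstituted alkene and leaves the trisubstituted enone alkene.

Step 7. Facial selectivity may be poor if the two silyloxy groups on the α face of 7 oppose the borane (a mismatched pair), and addition to the hindered, conjugated aldehyde may be slow. The fallback sets out from 7 and returns at 8. Plain methallylmagnesium chloride gives the carbinol as a mixture of C6 epimers F4, and Dess–Martin oxidation gives the ketone F5. Reduction with (R)-2-methyl-CBS-oxazaborolidine and catecholborane at −78 °C sets C6 by reagent-controlled hydride delivery, with the cyclopentenyl group as the large substituent, returning to (S)-8.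

Step 18. The risks are isomerisation of angelate to tiglate at 80 °C, incomplete acylation of the axial neopentyl O10, and base-induced migration of the p-nitrobenzoyl group from O2 to O10 before O10 is acylated. The fallback runs from 21 to 23. Both hydroxyls are acylated at rt with 2-[bis(2,2,2-trifluoroethoxy)phosphoryl]propanoic acid (DIC, DMAP) to give the bis-phosphonate F6. A double Still–Gennari olefination with acetaldehyde (KN(SiMe3)2, 18-crown-6, THF, −78 °C) then builds both Z alkenes in place, so no preformed angeloyl donor is exposed to heat.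

Step 19. Methanolysis of the C10 angelate, or its 1,3-migration to the freed O2, may compete because the C2 ester is itself hindered. The fallback runs from 19 to 24. The Evans–Tishchenko reaction of 19 is run with methoxyacetaldehyde to give the C2 methoxyacetate F7. Desilylation (TBAF/AcOH) gives the triol F8, and esterification as in step 18 gives the bis-angelate F9. The methoxyacetate is then cleaved with Yb(OTf)3 in methanol, a chelation-activated, non-basic transesterification that generates no alkoxide next to the C10 ester.

## Further compounds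

F1 | step 13 | (2Z,5S)-5-(tert-butyldiphenylsilyloxy)-5-[(3R)-3-(tert-butyldimethylsilyloxy)-2-methyl-5-oxocyclopent-1-en-1-yl]-3-methylpent-2-enal | O=C/C=C(/C)C[C@H](O[Si](c1ccccc1)(c1ccccc1)C(C)(C)C)C1=C(C)[C@H](O[Si](C)(C)C(C)(C)C)CC1=O
F2 | step 16 | 6β-(tert-butyldiphenylsilyloxy)-2α,4α,10β-trihydroxy-4β-isopropyl-1α,8-dimethyl-5β-H-hydroazul-8-ene | CC(C)(C)[Si](c1ccccc1)(c1ccccc1)O[C@H]1CC(C)=C[C@@H](O)[C@@]2(C)[C@H](O)C[C@@](O)(C(C)C)[C@H]12
F3 | step 14 | 2α-(tert-butyldimethylsilyloxy)-6β-(tert-butyldiphenylsilyloxy)-4α-hydroxy-4β-isopropenyl-1α,8-dimethyl-5β-H-hydroazul-8-en-10-one | CC(C)(C)[Si](c1ccccc1)(c1ccccc1)O[C@H]1CC(C)=CC(=O)[C@@]2(C)[C@H](O[Si](C)(C)C(C)(C)C)C[C@@](O)(C(C)=C)[C@H]12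
F4 | step 7 | 1-[(3R,5S)-3-(tert-butyldimethylsilyloxy)-2-methyl-5-(triethylsilyloxy)cyclopent-1-en-1-yl]-3-methylbut-3-en-1-ol, mixture of epimers at the carbinol carbon | C=C(C)CC(O)C1=C(C)[C@H](O[Si](C)(C)C(C)(C)C)C[C@@H]1O[Si](CC)(CC)CC
F5 | step 7 | 1-[(3R,5S)-3-(tert-butyldimethylsilyloxy)-2-methyl-5-(triethylsilyloxy)cyclopent-1-en-1-yl]-3-methylbut-3-en-1-one | C=C(C)CC(=O)C1=C(C)[C@H](O[Si](C)(C)C(C)(C)C)C[C@@H]1O[Si](CC)(CC)CC
F6 | step 18 | 6β,10β-bis{2-[bis(2,2,2-trifluoroethoxy)phosphoryl]propanoyloxy}-4α-hydroxy-4β-isopropyl-1α,8-dimethyl-2α-(4-nitrobenzoyloxy)-5β-H-hydroazul-8-ene (epimers at the phosphonate α-carbons) | CC(C(=O)O[C@H]1CC(C)=C[C@@H](OC(=O)C(C)P(=O)(OCC(F)(F)F)OCC(F)(F)F)[C@@]2(C)[C@H](OC(=O)c3ccc(cc3)[N+](=O)[O-])C[C@@](O)(C(C)C)[C@H]12)P(=O)(OCC(F)(F)F)OCC(F)(F)F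
F7 | step 19 | 6β-(tert-butyldiphenylsilyloxy)-4α,10β-dihydroxy-4β-isopropyl-2α-(methoxyacetoxy)-1α,8-dimethyl-5β-H-hydroazul-8-ene | CC(C)(C)[Si](c1ccccc1)(c1ccccc1)O[C@H]1CC(C)=C[C@@H](O)[C@@]2(C)[C@H](OC(=O)COC)C[C@@](O)(C(C)C)[C@H]12
F8 | step 19 | 4α,6β,10β-trihydroxy-4β-isopropyl-2α-(methoxyacetoxy)-1α,8-dimethyl-5β-H-hydroazul-8-ene | O[C@H]1CC(C)=C[C@@H](O)[C@@]2(C)[C@H](OC(=O)COC)C[C@@](O)(C(C)C)[C@H]12
F9 | step 19 | 6β,10β-bis[(Z)-2-methylbut-2-enoyloxy]-4α-hydroxy-4β-isopropyl-2α-(methoxyacetoxy)-1α,8-dimethyl-5β-H-hydroazul-8-ene | C/C=C(/C)C(=O)O[C@H]1CC(C)=C[C@@H](OC(=O)/C(C)=C\C)[C@@]2(C)[C@H](OC(=O)COC)C[C@@](O)(C(C)C)[C@H]12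
A1 | alternative 1 | hydroazulenone with C6 ketone (product of the anodic ring expansion) | O=C1CC(C)=C[C@@H](O[Si](C)(C)C(C)(C)C)[C@@]2(C)[C@H](O[Si](C(C)C)(C(C)C)C(C)C)C[C@@](O)(C(C)C)[C@H]12
A2 | alternative 1 | hydrindene β-hydroxy acid (six-membered ring C1, C5, C6, C8, C9, C10; C6 bears OH and CH2CO2H, either C6 epimer) | OC(=O)CC1(O)C(C)=C[C@@H](O[Si](C)(C)C(C)(C)C)[C@@]2(C)[C@H](O[Si](C(C)C)(C(C)C)C(C)C)C[C@@](O)(C(C)C)[C@H]12
A3 | alternative 2 | bicyclic cycloheptadiene ester (product of the formal (4+3) step) | CCOC=1CC(C(=O)OCC)=C[C@@H](O[Si](C)(C)C(C)(C)C)[C@@]2(C)[C@H](O[Si](C(C)C)(C(C)C)C(C)C)C[C@H](O[Si](CC)(CC)CC)C=12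
A4 | alternative 2 | 1-(1-ethoxyvinyl)-2-methyl-3-(triisopropylsilyloxy)-5-(triethylsilyloxy)cyclopent-1-ene | C=C(OCC)C1=C(C)[C@H](O[Si](C(C)C)(C(C)C)C(C)C)C[C@@H]1O[Si](CC)(CC)CC
A5 | alternative 2 | ethyl (E)-4-(tert-butyldimethylsilyloxy)-2-diazobut-3-enoate | CCOC(=O)C(=[N+]=[N-])/C=C/O[Si](C)(C)C(C)(C)C
A6 | alternative 3 | hydroazulene with free C10 hydroxyl (product of the chromium-mediated closure) | CC(C)(C)[Si](C)(C)O[C@H]1CC(C)=C[C@@H](O)[C@@]2(C)[C@H](O[Si](C(C)C)(C(C)C)C(C)C)C[C@@](O[Si](CC)(CC)CC)(C(C)C)[C@H]12
A7 | alternative 3 | cyclopentane carbaldehyde with the (Z)-alkenyl iodide chain on C5 | O=C[C@@]1(C)[C@H](O[Si](C(C)C)(C(C)C)C(C)C)C[C@@](O[Si](CC)(CC)CC)(C(C)C)[C@@H]1[C@@H](O[Si](C)(C)C(C)(C)C)C/C(C)=C\I
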